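The target is the erythro (7S,8R) arylglycerol β-aryl ether. The route rests on cutting C7–C8, the bond between the benzylic carbinol carbon on the guaiacyl ring and the carbon that carries the aryl ether oxygen of the syringyl-type ring and C9. With C9 raised to the acyl level, the O–C7–C8(OAr)–C9 array is an anti glycolate aldol pattern. A magnesium-catalysed direct anti-aldol joins a vanillin-derived aldehyde (glyceryl diol as benzyl ethers) to an N-(aryloxyacetyl)oxazolidinone (propanol chain as a cinnamate ester) and sets both stereocentres in one operation. One hydrogenation and one hydride reduction then uncover all five hydroxyl groups.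

Key step: step 4

Remark: lignan numbering is used for the propane chain (C7 benzylic carbinol carbon, C8 carbon bearing the aryl ether oxygen, C9 CH2OH). The target SMILES is read as (7S,8R), with 7-OH and 8-OAr anti in the zigzag drawing of Ar–C7–C8–C9. Compounds 1, 2, 4, 5 and 8 are taken as purchasable.

Step 1
Reactants: 1 vanillin; 2 1,3-bis(benzyloxy)propan-2-ol
Product: 3 4-{[1,3-bis(benzyloxy)propan-2-yl]oxy}-3-methoxybenzaldehyde
Conditions: PPh3, DIAD, THF, 0 °C to rt
Reagents that add atoms: none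
Why: Mitsunobu etherification, in which the acidic phenol of vanillin protonates the betaine and displaces the activated secondary alcohol, whose carbinol carbon is not a stereocentre.

Step 2
Reactants: 4 (4R)-4-benzyl-1,3-oxazolidin-2-one; 5 bromoacetyl bromide
Product: 7 (4R)-4-benzyl-3-(bromoacetyl)-1,3-oxazolidin-2-one, via lithium oxazolidinide 6 (not isolated)
Conditions: n-BuLi, THF, −78 °C; then 5, −78 °C
Reagents that add atoms: none
Why: N-acylation of the lithiated oxazolidinone, since acyl substitution at the acid bromide is much faster than SN2 at CH2Br at −78 °C and the C4 stereocentre is not touched.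

Step 3
Reactants: 7 (4R)-4-benzyl-3-(bromoacetyl)-1,3-oxazolidin-2-one; 8 methyl sinapate
Product: 9 methyl (2E)-3-(4-{2-[(4R)-4-benzyl-2-oxo-1,3-oxazolidin-3-yl]-2-oxoethoxy}-3,5-dimethoxyphenyl)prop-2-enoate
Conditions: K2CO3, acetone, rt
Reagents that add atoms: none
Why: Williamson ether synthesis, in which the hindered, weakly basic phenoxide should attack the activated α-bromo carbon in preference to the imide carbonyl.

Step 4
Reactants: 9 methyl (2E)-3-(4-{2-[(4R)-4-benzyl-2-oxo-1,3-oxazolidin-3-yl]-2-oxoethoxy}-3,5-dimethoxyphenyl)prop-2-enoate; 3 4-{[1,3-bis(benzyloxy)propan-2-yl]oxy}-3-methoxybenzaldehyde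
Product: 11 methyl (2E)-3-[4-({(2S,3S)-1-[(4R)-4-benzyl-2-oxo-1,3-oxazolidin-3-yl]-3-(4-{[1,3-bis(benzyloxy)propan-2-yl]oxy}-3-methoxyphenyl)-3-hydroxy-1-oxopropan-2-yl}oxy)-3,5-dimethoxyphenyl]prop-2-enoate, via TMS ether 10 (not isolated)
Conditions: MgCl2 (20 mol%), Et3N, TMSCl, EtOAc, rt; then 1 M HCl, THF, 0 °C
Reagents that add atoms: none
Why: MgCl2/Et3N soft-enolises the aryloxyacetyl imide, whose C–H is acidified by two-point binding to Mg(II) and by the α-aryloxy group, to a (Z)-magnesium enolate chelated between the enolate oxygen and the oxazolidinone carbonyl; this adds reversibly to the Mg-bound aldehyde through a boat-like six-membered transition state, and TMSCl silylates the magnesium aldolate, which makes the C7–C8 bond formation irreversible and returns Mg(II) to the cycle. The closest known reaction type is the Evans anti-aldol, the magnesium-halide-catalysed direct aldol of N-acyloxazolidinones with non-enolisable aromatic aldehydes. No ring is closed. C8 is controlled by the auxiliary: in the chelated enolate the C4 benzyl group covers one face, the aldehyde bonds to the other (the facial sense of chelate-controlled alkylation), and with the (4R)-auxiliary this gives 2S in the imide, which becomes 8R once C9 is reduced; C7 is controlled by the boat arrangement of the (Z)-enolate, which places the new hydroxyl anti to the aryloxy group (3S, later 7S). The step needs anti over syn selectivity and enolisation of the imide alone: the aldehyde has no α-hydrogen, and the enoate ester and the benzyl ethers are not touched by Et3N/TMSCl.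

Step 5
Reactants: 11 methyl (2E)-3-[4-({(2S,3S)-1-[(4R)-4-benzyl-2-oxo-1,3-oxazolidin-3-yl]-3-(4-{[1,3-bis(benzyloxy)propan-2-yl]oxy}-3-methoxyphenyl)-3-hydroxy-1-oxopropan-2-yl}oxy)-3,5-dimethoxyphenyl]prop-2-enoate
Product: 12 methyl 3-[4-({(2S,3S)-1-[(4R)-4-benzyl-2-oxo-1,3-oxazolidin-3-yl]-3-{4-[(1,3-dihydroxypropan-2-yl)oxy]-3-methoxyphenyl}-3-hydroxy-1-oxopropan-2-yl}oxy)-3,5-dimethoxyphenyl]propanoate
Conditions: H2 (1 atm), Pd/C, EtOAc–EtOH, rt
Reagents that add atoms: none
Why: Catalytic hydrogenation saturates the conjugated alkene and hydrogenolysis cleaves both primary alkyl benzyl ethers, while the secondary benzylic alcohol should survive in the absence of acid and no stereocentre is touched.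

Step 6
Reactants: 12 methyl 3-[4-({(2S,3S)-1-[(4R)-4-benzyl-2-oxo-1,3-oxazolidin-3-yl]-3-{4-[(1,3-dihydroxypropan-2-yl)oxy]-3-methoxyphenyl}-3-hydroxy-1-oxopropan-2-yl}oxy)-3,5-dimethoxyphenyl]propanoate
Product: 13 (1S,2R)-1-{4-[(1,3-dihydroxypropan-2-yl)oxy]-3-methoxyphenyl}-2-[4-(3-hydroxypropyl)-2,6-dimethoxyphenoxy]propane-1,3-diol
Conditions: LiBH4 (excess), MeOH, THF, 0 °C to rt
Reagents that add atoms: none
Why: Lithium borohydride reduction cleaves the N-acyloxazolidinone at the exocyclic carbonyl to the C9 primary alcohol (auxiliary 4 is released) and reduces the methyl ester to the 3-hydroxypropyl chain, and reduction should outrun enolisation at C8, so both stereocentres are kept.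

Compound list
1 | vanillin (4-hydroxy-3-methoxybenzaldehyde) | COc1cc(C=O)ccc1O | starting material
2 | 1,3-bis(benzyloxy)propan-2-ol | OC(COCc1ccccc1)COCc1ccccc1 | starting material
3 | 4-{[1,3-bis(benzyloxy)propan-2-yl]oxy}-3-methoxybenzaldehyde | COc1cc(C=O)ccc1OC(COCc1ccccc1)COCc1ccccc1 | intermediate
4 | (4R)-4-benzyl-1,3-oxazolidin-2-one | O=C1N[C@H](Cc2ccccc2)CO1 | starting material
5 | bromoacetyl bromide | BrCC(Br)=O | starting material
6 | lithium (4R)-4-benzyl-2-oxo-1,3-oxazolidin-3-ide (formed in the flask) | [Li+].O=C1[N-][C@H](Cc2ccccc2)CO1 | intermediate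
7 | (4R)-4-benzyl-3-(bromoacetyl)-1,3-oxazolidin-2-one | O=C(CBr)N1[C@H](Cc2ccccc2)COC1=O | intermediate
8 | methyl sinapate (methyl (2E)-3-(4-hydroxy-3,5-dimethoxyphenyl)prop-2-enoate) | COC(=O)/C=C/c1cc(OC)c(O)c(OC)c1 | starting material
9 | methyl (2E)-3-(4-{2-[(4R)-4-benzyl-2-oxo-1,3-oxazolidin-3-yl]-2-oxoethoxy}-3,5-dimethoxyphenyl)prop-2-enoate | COC(=O)/C=C/c1cc(OC)c(OCC(=O)N2[C@H](Cc3ccccc3)COC2=O)c(OC)c1 | intermediate
10 | O-trimethylsilyl ether of 11 (formed in the flask), (2S,3S) in the acyl chain, (4R) in the auxiliary | COc1cc([C@H](O[Si](C)(C)C)[C@@H](C(=O)N2[C@H](Cc3ccccc3)COC2=O)Oc2c(OC)cc(/C=C/C(=O)OC)cc2OC)ccc1OC(COCc1ccccc1)COCc1ccccc1 | intermediate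
11 | methyl (2E)-3-[4-({(2S,3S)-1-[(4R)-4-benzyl-2-oxo-1,3-oxazolidin-3-yl]-3-(4-{[1,3-bis(benzyloxy)propan-2-yl]oxy}-3-methoxyphenyl)-3-hydroxy-1-oxopropan-2-yl}oxy)-3,5-dimethoxyphenyl]prop-2-enoate | COc1cc([C@H](O)[C@@H](C(=O)N2[C@H](Cc3ccccc3)COC2=O)Oc2c(OC)cc(/C=C/C(=O)OC)cc2OC)ccc1OC(COCc1ccccc1)COCc1ccccc1 | intermediate
12 | methyl 3-[4-({(2S,3S)-1-[(4R)-4-benzyl-2-oxo-1,3-oxazolidin-3-yl]-3-{4-[(1,3-dihydroxypropan-2-yl)oxy]-3-methoxyphenyl}-3-hydroxy-1-oxopropan-2-yl}oxy)-3,5-dimethoxyphenyl]propanoate | COc1cc([C@H](O)[C@@H](C(=O)N2[C@H](Cc3ccccc3)COC2=O)Oc2c(OC)cc(CCC(=O)OC)cc2OC)ccc1OC(CO)CO | intermediate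
13 | (1S,2R)-1-{4-[(1,3-dihydroxypropan-2-yl)oxy]-3-methoxyphenyl}-2-[4-(3-hydroxypropyl)-2,6-dimethoxyphenoxy]propane-1,3-diol | COc1cc([C@H](O)[C@@H](CO)Oc2c(OC)cc(CCCO)cc2OC)ccc1OC(CO)CO | target

Total step count: 6
Longest linear sequence: 5 steps (steps 2, 3, 4, 5, 6)

Steps most likely to fail

1. Step 4. The electron-rich aldehyde is a weak acceptor, so the magnesium aldolate may revert before it is silylated and conversion may stall. The bulky α-aryloxy group may also erode the preference for the anti pathway, and the use of an α-aryloxy donor in this reaction is an extrapolation. The fallback sets out from 9 and 3 and comes back at 11. It replaces the catalytic, reversible magnesium manifold by a stoichiometric, irreversible boron aldol through an open transition state. Imide 9 is converted with Bu2BOTf and iPr2NEt (CH2Cl2, −78 to 0 °C) into the (Z)-dibutylboron enolate F1. F1 is added at −78 °C to aldehyde 3 precomplexed with Et2AlCl. The Lewis-acid-bound aldehyde should attack the enolate face left free by the C4 benzyl group through an open transition state, a known route to anti adducts with the same α-configuration. Work-up with MeOH and pH 7 buffer should then give 11.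

2. Step 6. Under the basic hydride conditions the β-hydroxy imide may undergo retro-aldol cleavage of C7–C8. Hydride may also attack the ring carbonyl of the hindered imide, and the methyl ester may be reduced incompletely. The fallback sets out from 12 and comes back at 13, and it separates cleavage from reduction. LiOH/H2O2 (THF–H2O, 0 °C to rt) should remove the auxiliary at the exocyclic carbonyl and saponify the methyl ester to give (2S,3S)-2-[4-(2-carboxyethyl)-2,6-dimethoxyphenoxy]-3-{4-[(1,3-dihydroxypropan-2-yl)oxy]-3-methoxyphenyl}-3-hydroxypropanoic acid F2. BH3·THF (0 °C to rt, MeOH quench) should then reduce both carboxylic acids to give 13.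

3. Step 5. The two alkyl benzyl ethers are cleaved slowly, and during that time the electron-rich benzylic C7–O bond may be hydrogenolysed; debenzylation may also stall. The fallback sets out from 1 (and uses 9) and comes back at 13. It replaces the benzyl ethers by silyl ethers, so that only a fast alkene hydrogenation is needed. Glycerol is bis-silylated (TBSCl, imidazole, CH2Cl2) to 1,3-bis(tert-butyldimethylsilyloxy)propan-2-ol F3. Mitsunobu coupling of F3 with 1 (PPh3, DIAD, THF) gives 4-{[1,3-bis(tert-butyldimethylsilyloxy)propan-2-yl]oxy}-3-methoxybenzaldehyde F4. The aldol of step 4 between F4 and 9 gives the TMS ether F5, which citric acid in aqueous MeOH should cleave selectively to the bis-TBS aldol adduct F6. A short hydrogenation (H2, Pd/C, EtOAc) saturates only the enoate to give the saturated ester F7. LiBH4/MeOH in THF gives the bis-TBS triol F8, and TBAF buffered with AcOH in THF gives 13.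

Further compounds
F1 | step 4 | methyl (2E)-3-{4-[((Z)-2-[(4R)-4-benzyl-2-oxo-1,3-oxazolidin-3-yl]-2-[(dibutylboranyl)oxy]ethenyl)oxy]-3,5-dimethoxyphenyl}prop-2-enoate | COC(=O)/C=C/c1cc(OC)c(O/C=C(\OB(CCCC)CCCC)N2[C@H](Cc3ccccc3)COC2=O)c(OC)c1
F2 | step 6 | (2S,3S)-2-[4-(2-carboxyethyl)-2,6-dimethoxyphenoxy]-3-{4-[(1,3-dihydroxypropan-2-yl)oxy]-3-methoxyphenyl}-3-hydroxypropanoic acid | COc1cc([C@H](O)[C@@H](C(=O)O)Oc2c(OC)cc(CCC(=O)O)cc2OC)ccc1OC(CO)CO
F3 | step 5 | 1,3-bis(tert-butyldimethylsilyloxy)propan-2-ol | CC(C)(C)[Si](C)(C)OCC(O)CO[Si](C)(C)C(C)(C)C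
F4 | step 5 | 4-{[1,3-bis(tert-butyldimethylsilyloxy)propan-2-yl]oxy}-3-methoxybenzaldehyde | COc1cc(C=O)ccc1OC(CO[Si](C)(C)C(C)(C)C)CO[Si](C)(C)C(C)(C)C
F5 | step 5 | O-trimethylsilyl ether of F6, (2S,3S) in the acyl chain, (4R) in the auxiliary | COc1cc([C@H](O[Si](C)(C)C)[C@@H](C(=O)N2[C@H](Cc3ccccc3)COC2=O)Oc2c(OC)cc(/C=C/C(=O)OC)cc2OC)ccc1OC(CO[Si](C)(C)C(C)(C)C)CO[Si](C)(C)C(C)(C)C
F6 | step 5 | methyl (2E)-3-[4-({(2S,3S)-1-[(4R)-4-benzyl-2-oxo-1,3-oxazolidin-3-yl]-3-(4-{[1,3-bis(tert-butyldimethylsilyloxy)propan-2-yl]oxy}-3-methoxyphenyl)-3-hydroxy-1-oxopropan-2-yl}oxy)-3,5-dimethoxyphenyl]prop-2-enoate | COc1cc([C@H](O)[C@@H](C(=O)N2[C@H](Cc3ccccc3)COC2=O)Oc2c(OC)cc(/C=C/C(=O)OC)cc2OC)ccc1OC(CO[Si](C)(C)C(C)(C)C)CO[Si](C)(C)C(C)(C)C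
F7 | step 5 | methyl 3-[4-({(2S,3S)-1-[(4R)-4-benzyl-2-oxo-1,3-oxazolidin-3-yl]-3-(4-{[1,3-bis(tert-butyldimethylsilyloxy)propan-2-yl]oxy}-3-methoxyphenyl)-3-hydroxy-1-oxopropan-2-yl}oxy)-3,5-dimethoxyphenyl]propanoate | COc1cc([C@H](O)[C@@H](C(=O)N2[C@H](Cc3ccccc3)COC2=O)Oc2c(OC)cc(CCC(=O)OC)cc2OC)ccc1OC(CO[Si](C)(C)C(C)(C)C)CO[Si](C)(C)C(C)(C)C
F8 | step 5 | (1S,2R)-1-(4-{[1,3-bis(tert-butyldimethylsilyloxy)propan-2-yl]oxy}-3-methoxyphenyl)-2-[4-(3-hydroxypropyl)-2,6-dimethoxyphenoxy]propane-1,3-diol | COc1cc([C@H](O)[C@@H](CO)Oc2c(OC)cc(CCCO)cc2OC)ccc1OC(CO[Si](C)(C)C(C)(C)C)CO[Si](C)(C)C(C)(C)C
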